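**Retrosynthetic overview**

- Structural feature: the C1 aryl ketone with its C2 carbinol on the 2',4'-dihydroxyphenyl ring maps onto C4 and C3 of a 4,7-dihydroxycoumarin. The ring oxygen O1 becomes the 2'-OH, the 7-oxygen becomes the 4'-OH, and the lactone carbon C2 is lost as CO2.
- Target 12 comes from silyl ether 11 by desilylation. 11 comes from the 3-hydroxychromane-2,4-dione 8 by lactone hydrolysis, decarboxylation and enantioselective protonation at C2 (the only new bond is C2–H).
- 8 comes from 3-farnesyl-4-hydroxycoumarin 6 by hydroxylation at C3. 6 comes from the 7-O-silyl coumarin 3 and farnesyl carbonate 5 by palladium-catalysed C3 allylation.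
- The 7-OH is silylated so that allylation, hydroxylation and the protonation step see one acidic phenol fewer.
- No ring is formed: the benzene and pyranone rings arrive with 1, and the pyranone ring is opened in the key step.

Key step: step 5

Assumption: the facial sense of the chiral proton shuttle cannot be predicted; the catalyst pseudoenantiomer that delivers (R)-11 would be identified by a test reaction.

**Route**

Step 1
Reactants: 1 4,7-dihydroxycoumarin
Product: 3 4-hydroxy-7-(triisopropylsilyloxy)-2H-chromen-2-one, via bis-silyl ether 2 (not isolated)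
Conditions: iPr3SiCl (2.3 equiv), imidazole (5 equiv), DMF, 25 °C; then K2CO3 (1.1 equiv), MeOH/THF, 0 °C; aq. HCl to pH 3–4
Reagents that add atoms: triisopropylsilyl chloride, CC(C)[Si](Cl)(C(C)C)C(C)C
Why: Bis-silylation followed by carbonate-mediated methanolysis should remove only the silyl group on O4, which is a vinylogous silyl ester of an acid of pKa near 4, while the hindered aryl silyl ether on O7 stays (the selective silyl ester cleavage used for hydroxy acids).

Step 2
Reactants: 4 (2E,6E)-farnesol
Product: 5 methyl (2E,6E)-3,7,11-trimethyldodeca-2,6,10-trien-1-yl carbonate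
Conditions: ClCO2Me (1.5 equiv), pyridine (2 equiv), CH2Cl2, 0 °C
Reagents that add atoms: methyl chloroformate, COC(=O)Cl
Why: O-acylation of a primary allylic alcohol with a chloroformate under pyridine should proceed without allylic transposition or change of alkene geometry.

Step 3
Reactants: 3 4-hydroxy-7-(triisopropylsilyloxy)-2H-chromen-2-one (1.2 equiv); 5 methyl farnesyl carbonate
Product: 6 4-hydroxy-3-[(2E,6E)-3,7,11-trimethyldodeca-2,6,10-trien-1-yl]-7-(triisopropylsilyloxy)-2H-chromen-2-one
Conditions: Pd(PPh3)4 (5 mol%), degassed THF, 40 °C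
Reagents that add atoms: none
Why: Tsuji–Trost allylation: zerovalent palladium ionises 5 with release of CO2 and methoxide, which deprotonates the acidic 4-hydroxycoumarin, and the soft anion should attack the unsubstituted terminus of the pi-farnesyl complex through C3, with O-allylated isomers re-ionising and draining to the C-allyl product.

Step 4
Reactants: 6 3-farnesyl-4-hydroxy-7-(triisopropylsilyloxy)coumarin
Product: 8 rac-3-hydroxy-3-[(2E,6E)-3,7,11-trimethyldodeca-2,6,10-trien-1-yl]-7-(triisopropylsilyloxy)chromane-2,4-dione, via potassium enolate 7 (not isolated)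
Conditions: KN(SiMe3)2 (1.05 equiv), THF, −78 °C; 2-(benzenesulfonyl)-3-phenyloxaziridine (1.2 equiv), −78 to 0 °C; AcOH quench at −20 °C; rapid chromatography on deactivated silica
Reagents that add atoms: 2-(benzenesulfonyl)-3-phenyloxaziridine, O=S(=O)(c1ccccc1)N1OC1c1ccccc1
Why: Electrophilic alpha-hydroxylation of a 1,3-dicarbonyl enolate with an N-sulfonyloxaziridine should place oxygen on C3, the only nucleophilic carbon, and leave the three trisubstituted alkenes untouched; the racemic C3 centre is of no consequence because it is erased in step 5.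

Step 5
Reactants: 8 rac-3-farnesyl-3-hydroxy-7-(triisopropylsilyloxy)chromane-2,4-dione
Product: 11 (2R,4E,8E)-2-hydroxy-1-[2-hydroxy-4-(triisopropylsilyloxy)phenyl]-5,9,13-trimethyltetradeca-4,8,12-trien-1-one, via ring-opened keto acid 9 (not isolated), via enediol 10 (not isolated)
Conditions: quinidine- or quinine-derived 9-amino(9-deoxy)epi-cinchona 3,5-bis(trifluoromethyl)phenyl thiourea (20 mol%, whichever pseudoenantiomer leads to the 2R product), H2O (3 equiv), degassed toluene/THF (4:1), argon, 0 °C; cold aq. citric acid wash
Reagents that add atoms: none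
Why: Proposed new method: the quinuclidine nitrogen acts as general base for addition of water to the aryl lactone carbonyl of 8, which is activated by the geminal hydroxyl and ketone and releases a chelated 2-acylphenol, giving keto acid 9 as its chiral ammonium carboxylate; this beta-keto carboxylate loses CO2 (the water oxygen leaves with it) to give enediol 10 held by the thiourea N–H bonds, and the quinuclidinium N–H then transfers its proton to C2. The closest known reaction type is the cinchona-amine-mediated enantioselective decarboxylative protonation of malonic half-esters and alpha-amino malonate hemiesters; a lactone opened in the same flask and an enediol as the prochiral intermediate go beyond it. No ring is closed and no skeletal bond is formed; the only new bond is C2–H. The C2 stereocenter is set by the catalyst, which should shield one face of the planar enediol inside the hydrogen-bonded ion pair, the racemic C3 centre of 8 having been erased on decarboxylation. Protonation must occur at C2 and not at C1, which is secured because C2 protonation gives the carbonyl conjugated to the electron-rich aryl ring and chelated by the 2'-OH, whereas C1 protonation would give a non-conjugated benzylic carbinol. Exclusion of oxygen (the enediol would autoxidise to the 1,2-dione), a small excess of water, low temperature and removal of the amine by the acid wash are needed to hold back uncatalysed protonation and enolisation of the product.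

Step 6
Reactants: 11 (R)-4'-O-triisopropylsilyl alpha-hydroxy ketone
Product: 12 (2R,4E,8E)-1-(2,4-dihydroxyphenyl)-2-hydroxy-5,9,13-trimethyltetradeca-4,8,12-trien-1-one
Conditions: Bu4NF (1.2 equiv), AcOH (1.5 equiv), THF, 0 °C; chromatography on neutral silica
Reagents that add atoms: none
Why: Fluoride attack on silicon releases the 4'-phenoxide, a good leaving group para to the ketone, and the acetic acid buffer should prevent enolisation of the alpha-hydroxy ketone, so the C2 configuration is expected to be kept.

**Compound list**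

1 | 4,7-dihydroxy-2H-chromen-2-one (4,7-dihydroxycoumarin) | O=c1cc(O)c2ccc(O)cc2o1 | starting material
2 | 4,7-bis(triisopropylsilyloxy)-2H-chromen-2-one | O=c1cc(O[Si](C(C)C)(C(C)C)C(C)C)c2ccc(O[Si](C(C)C)(C(C)C)C(C)C)cc2o1 | intermediate
3 | 4-hydroxy-7-(triisopropylsilyloxy)-2H-chromen-2-one | O=c1cc(O)c2ccc(O[Si](C(C)C)(C(C)C)C(C)C)cc2o1 | intermediate
4 | (2E,6E)-3,7,11-trimethyldodeca-2,6,10-trien-1-ol ((2E,6E)-farnesol) | CC(C)=CCC/C(C)=C/CC/C(C)=C/CO | starting material
5 | methyl (2E,6E)-3,7,11-trimethyldodeca-2,6,10-trien-1-yl carbonate | CC(C)=CCC/C(C)=C/CC/C(C)=C/COC(=O)OC | intermediate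
6 | 4-hydroxy-3-[(2E,6E)-3,7,11-trimethyldodeca-2,6,10-trien-1-yl]-7-(triisopropylsilyloxy)-2H-chromen-2-one | CC(C)=CCC/C(C)=C/CC/C(C)=C/Cc1c(O)c2ccc(O[Si](C(C)C)(C(C)C)C(C)C)cc2oc1=O | intermediate
7 | potassium 2-oxo-3-[(2E,6E)-3,7,11-trimethyldodeca-2,6,10-trien-1-yl]-7-(triisopropylsilyloxy)-2H-chromen-4-olate | [K+].CC(C)=CCC/C(C)=C/CC/C(C)=C/Cc1c([O-])c2ccc(O[Si](C(C)C)(C(C)C)C(C)C)cc2oc1=O | intermediate
8 | rac-3-hydroxy-3-[(2E,6E)-3,7,11-trimethyldodeca-2,6,10-trien-1-yl]-7-(triisopropylsilyloxy)chromane-2,4-dione | CC(C)=CCC/C(C)=C/CC/C(C)=C/CC1(O)C(=O)Oc2cc(O[Si](C(C)C)(C(C)C)C(C)C)ccc2C1=O | intermediate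
9 | rac-(4E,8E)-2-hydroxy-2-[2-hydroxy-4-(triisopropylsilyloxy)benzoyl]-5,9,13-trimethyltetradeca-4,8,12-trienoic acid | CC(C)=CCC/C(C)=C/CC/C(C)=C/CC(O)(C(=O)O)C(=O)c1ccc(O[Si](C(C)C)(C(C)C)C(C)C)cc1O | intermediate
10 | (4E,8E)-1-[2-hydroxy-4-(triisopropylsilyloxy)phenyl]-5,9,13-trimethyltetradeca-1,4,8,12-tetraene-1,2-diol (C1=C2 geometry not defined) | CC(C)=CCC/C(C)=C/CC/C(C)=C/CC(O)=C(O)c1ccc(O[Si](C(C)C)(C(C)C)C(C)C)cc1O | intermediate
11 | (2R,4E,8E)-2-hydroxy-1-[2-hydroxy-4-(triisopropylsilyloxy)phenyl]-5,9,13-trimethyltetradeca-4,8,12-trien-1-one | CC(C)=CCC/C(C)=C/CC/C(C)=C/C[C@@H](O)C(=O)c1ccc(O[Si](C(C)C)(C(C)C)C(C)C)cc1O | intermediate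
12 | (2R,4E,8E)-1-(2,4-dihydroxyphenyl)-2-hydroxy-5,9,13-trimethyltetradeca-4,8,12-trien-1-one | CC(C)=CCC/C(C)=C/CC/C(C)=C/C[C@@H](O)C(=O)c1ccc(O)cc1O | target

**Step count**

Total steps: 6. Longest linear sequence: 5 steps (1 → 3 → 6 → 8 → 11 → 12, or equally 4 → 5 → 6 → 8 → 11 → 12).

**Steps most likely to fail**

1. Step 5 (proposed new method). What may go wrong:
- Proton transfer from water or from the liberated 2'-phenol outside the chiral ion pair would lower the enantiomeric purity.
- The amine could racemise the product through the enediol.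
- The enediol could autoxidise.
- The lactone could open too slowly at low temperature.

Fallback by known chemistry, setting out from 6 and returning at 12: hot aqueous-ethanolic KOH under argon should hydrolyse the lactone, decarboxylate the beta-keto acid and remove the silyl group, giving (4E,8E)-1-(2,4-dihydroxyphenyl)-5,9,13-trimethyltetradeca-4,8,12-trien-1-one F1. Both phenols are then capped (NaH, MeOCH2Cl, DMF, 0 °C) to give (4E,8E)-1-[2,4-bis(methoxymethoxy)phenyl]-5,9,13-trimethyltetradeca-4,8,12-trien-1-one F2. Asymmetric enolate hydroxylation (NaN(SiMe3)2, THF, −78 °C, then enantiopure (camphorsulfonyl)oxaziridine, the (−)-reagent being expected to give the R configuration by analogy with simple aryl alkyl ketone enolates) should give (2R,4E,8E)-1-[2,4-bis(methoxymethoxy)phenyl]-2-hydroxy-5,9,13-trimethyltetradeca-4,8,12-trien-1-one F3. Dilute HCl in MeOH at 25–40 °C then removes both acetals to give 12.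

2. Step 4. What may go wrong:
- Oxygen transfer to the weakly nucleophilic, highly stabilised enolate may be slow.
- The tertiary alkoxide may undergo acyloin-type ring contraction.
- The alkoxide may add to the sulfonimine by-product.

Fallback, setting out from 6 and returning at 8: base-mediated autoxidation in place of electrophilic oxygen transfer (K2CO3, O2 at 1 atm, P(OEt)3, DMSO, 25 °C). The enolate should take up dioxygen to give rac-3-hydroperoxy-3-[(2E,6E)-3,7,11-trimethyldodeca-2,6,10-trien-1-yl]-7-(triisopropylsilyloxy)chromane-2,4-dione F4, which triethyl phosphite reduces in the same flask to 8.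

3. Step 3. What may go wrong:
- The 2E geometry may erode by syn/anti exchange in the pi-allyl complex before the weakly nucleophilic anion attacks.
- A second allylation at C3 may occur.
- O-allyl isomers may persist.

Fallback, setting out from 4 and 3 and returning at 6: direct SN2 alkylation without a pi-allyl intermediate. Farnesol is converted with PBr3 in Et2O at −10 °C into (2E,6E)-farnesyl bromide F5. This alkylates the lithium salt of 3 (LiOH, 1 equiv) in a hydrogen-bond-donating medium (2,2,2-trifluoroethanol/THF, 25 °C), which masks the oxygen termini and should favour carbon, as in the C-alkylation of cyclic 1,3-diones with allylic halides in protic solvents.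

**Further compounds**

F1 | step 5 | (4E,8E)-1-(2,4-dihydroxyphenyl)-5,9,13-trimethyltetradeca-4,8,12-trien-1-one | CC(C)=CCC/C(C)=C/CC/C(C)=C/CCC(=O)c1ccc(O)cc1O
F2 | step 5 | (4E,8E)-1-[2,4-bis(methoxymethoxy)phenyl]-5,9,13-trimethyltetradeca-4,8,12-trien-1-one | CC(C)=CCC/C(C)=C/CC/C(C)=C/CCC(=O)c1ccc(OCOC)cc1OCOC
F3 | step 5 | (2R,4E,8E)-1-[2,4-bis(methoxymethoxy)phenyl]-2-hydroxy-5,9,13-trimethyltetradeca-4,8,12-trien-1-one | CC(C)=CCC/C(C)=C/CC/C(C)=C/C[C@@H](O)C(=O)c1ccc(OCOC)cc1OCOC
F4 | step 4 | rac-3-hydroperoxy-3-[(2E,6E)-3,7,11-trimethyldodeca-2,6,10-trien-1-yl]-7-(triisopropylsilyloxy)chromane-2,4-dione | CC(C)=CCC/C(C)=C/CC/C(C)=C/CC1(OO)C(=O)Oc2cc(O[Si](C(C)C)(C(C)C)C(C)C)ccc2C1=O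
F5 | step 3 | (2E,6E)-1-bromo-3,7,11-trimethyldodeca-2,6,10-triene (farnesyl bromide) | CC(C)=CCC/C(C)=C/CC/C(C)=C/CBr
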